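## Retrosynthetic overview
1. Last step: thirteen-fold O-demethylation of the fully methylated pentaaryl compound. Methyl is the only permanent protecting group.
2. Ether A–O–B: Ullmann coupling of a ring B phenol with 1-bromo-3,5-dimethoxybenzene. The phenol comes from a ring B aldehyde by Baeyer–Villiger oxidation.
3. Ether B–O–C: Ullmann coupling of the single free phenol of ring C (C1–OH) with 2-bromo-4,6-dimethoxybenzaldehyde.
4. Ring C phenol: from a 2,6-dimethoxy-3,5-diaryl-1,4-benzoquinone by reduction and steric differentiation of the two hydroxyls. The two methoxy groups enter by chloride displacement.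
5. Key C–C bonds C–D and C–E: two successive intermolecular Michael additions of 1,3,5-trimethoxybenzene to 2,6-dichloro-1,4-benzoquinone. No ring is built; five bought benzene rings are joined in the order C+D, +E, +B, +A.

Labels: ring A is the 3,5-dihydroxyphenoxy ring, ring B the central ring carrying both ether oxygens, ring C the hexasubstituted ring, and rings D and E the 2,4,6-trihydroxyphenyl rings. In ring C, C1 bears O–ring B, C2/C4/C6 bear OH, and C3/C5 bear rings D and E. The quinones use the same locants.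

Assumption: the SMILES has no stereocentre and no stereogenic axis (rings D and E are symmetric about their biaryl bonds), so the target is achiral, no step creates a stereocentre, and the one compound drawn is made.

## Route

Step 1
Reactants: 1 2,6-dichloro-1,4-benzoquinone; 2 1,3,5-trimethoxybenzene
Product: 4 2,6-dichloro-3-(2,4,6-trimethoxyphenyl)-1,4-benzoquinone, via monoaryl hydroquinone 3 (not isolated)
Conditions: 1 (1.3 equiv), 2 (1.0 equiv, slow addition), In(OTf)3 (10 mol %), MeCN, 0 °C to rt, N2; then DDQ (1.1 equiv), rt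
Reagents that add atoms: none
Why: Michael (1,4-conjugate) addition of an enol-ether-type π-nucleophile to a Lewis-acid-activated quinone, in which 2 attacks the unsubstituted C3 (β to the C1 carbonyl and less crowded than the C–Cl carbons), tautomerisation gives 3, and DDQ dehydrogenation restores the acceptor.

Step 2
Reactants: 4 2,6-dichloro-3-(2,4,6-trimethoxyphenyl)-1,4-benzoquinone; 2 1,3,5-trimethoxybenzene
Product: 6 2,6-dichloro-3,5-bis(2,4,6-trimethoxyphenyl)-1,4-benzoquinone, via diaryl hydroquinone 5 (not isolated)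
Conditions: 2 (1.5 equiv), In(OTf)3 (20 mol %), MeCN, 40 °C, N2; then DDQ (1.1 equiv), rt
Reagents that add atoms: none
Why: This second intermolecular Michael addition is the key C–C bond formation, because C5 is the only unsubstituted acceptor carbon left in 4 and lies remote from the first aryl group, so conjugate addition and DDQ dehydrogenation fix the 3,5-diaryl pattern unambiguously.

Step 3
Reactants: 6 2,6-dichloro-3,5-bis(2,4,6-trimethoxyphenyl)-1,4-benzoquinone
Product: 7 2,6-dimethoxy-3,5-bis(2,4,6-trimethoxyphenyl)-1,4-benzoquinone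
Conditions: NaOMe (5 equiv), dry MeOH/THF 1:1, 0 °C to 50 °C
Reagents that add atoms: sodium methoxide, [Na+].[O-]C
Why: Addition–elimination (vinylogous acyl substitution) works because each C–Cl carbon is β to the C4 carbonyl, so methoxide adds in conjugate fashion and expels chloride, while the aryl-bearing carbons carry no leaving group.

Step 4
Reactants: 7 2,6-dimethoxy-3,5-bis(2,4,6-trimethoxyphenyl)-1,4-benzoquinone
Product: 8 2,6-dimethoxy-3,5-bis(2,4,6-trimethoxyphenyl)benzene-1,4-diol
Conditions: Na2S2O4 (5 equiv), THF/H2O, rt, Ar; used at once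
Reagents that add atoms: none
Why: Dithionite reduction of a quinone to its hydroquinone is fast and touches neither the aryl methyl ethers nor the biaryl bonds.

Step 5
Reactants: 8 2,6-dimethoxy-3,5-bis(2,4,6-trimethoxyphenyl)benzene-1,4-diol
Product: 9 4-hydroxy-2,6-dimethoxy-3,5-bis(2,4,6-trimethoxyphenyl)phenyl pivalate
Conditions: PivCl (1.05 equiv), Et3N (1.5 equiv), DMAP (5 mol %), CH2Cl2, −20 °C to 0 °C, Ar
Reagents that add atoms: pivaloyl chloride, CC(C)(C)C(=O)Cl
Why: Sterically controlled O-acylation is selective because C1–OH is flanked only by two methoxy groups whereas C4–OH sits between two perpendicular 2,6-dimethoxyaryl rings, so one equivalent of the bulky acyl chloride takes C1–OH.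

Step 6
Reactants: 9 4-hydroxy-2,6-dimethoxy-3,5-bis(2,4,6-trimethoxyphenyl)phenyl pivalate
Product: 10 2,4,6-trimethoxy-3,5-bis(2,4,6-trimethoxyphenyl)phenyl pivalate
Conditions: MeI (5 equiv), Cs2CO3 (2 equiv), dry DMF, 40 °C
Reagents that add atoms: iodomethane, CI
Why: In this Williamson ether synthesis the caesium phenoxide of the hindered C4–OH is alkylated by the smallest electrophile by SN2, while the aryl pivalate is inert to carbonate in dry DMF.

Step 7
Reactants: 10 2,4,6-trimethoxy-3,5-bis(2,4,6-trimethoxyphenyl)phenyl pivalate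
Product: 11 2,4,6-trimethoxy-3,5-bis(2,4,6-trimethoxyphenyl)phenol
Conditions: KOH (5 equiv), MeOH/THF/H2O, 60 °C, Ar; then 1 M HCl
Reagents that add atoms: none
Why: Saponification of an aryl ester benefits from the good phenoxide leaving group even for a pivalate and frees C1–OH as the only hydroxyl of the molecule.

Step 8
Reactants: 12 1-bromo-3,5-dimethoxybenzene
Product: 14 2-bromo-4,6-dimethoxybenzaldehyde, via aryl iminium salt 13 (not isolated)
Conditions: POCl3 (2 equiv), DMF, 0 °C to 95 °C; then ice-water; recrystallisation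
Reagents that add atoms: N,N-dimethylformamide, CN(C)C=O; water, O
Why: In this Vilsmeier–Haack formylation the chloroiminium ion attacks the position ortho to one methoxy group and para to the other rather than the site between both methoxy groups, and hydrolysis of 13 gives the aldehyde, with the minor 4-bromo isomer removed by crystallisation.

Step 9
Reactants: 11 2,4,6-trimethoxy-3,5-bis(2,4,6-trimethoxyphenyl)phenol; 14 2-bromo-4,6-dimethoxybenzaldehyde
Product: 15 2,4-dimethoxy-6-[2,4,6-trimethoxy-3,5-bis(2,4,6-trimethoxyphenyl)phenoxy]benzaldehyde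
Conditions: 14 (1.5 equiv), CuI (20 mol %), picolinic acid (40 mol %), K3PO4 (2.5 equiv), dry degassed DMSO, 100 °C, Ar
Reagents that add atoms: none
Why: This Ullmann diaryl ether synthesis under monovalent copper catalysis uses a picolinate ligand that tolerates di-ortho-substituted phenols, the ortho-formyl group activates the C–Br bond, and 11 offers a single nucleophilic site.

Step 10
Reactants: 15 2,4-dimethoxy-6-[2,4,6-trimethoxy-3,5-bis(2,4,6-trimethoxyphenyl)phenoxy]benzaldehyde
Product: 17 2,4-dimethoxy-6-[2,4,6-trimethoxy-3,5-bis(2,4,6-trimethoxyphenyl)phenoxy]phenol, via aryl formate 16 (not isolated)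
Conditions: mCPBA (1.3 equiv), CH2Cl2, 0 °C to rt; NaHCO3 wash, solvent swap; K2CO3 (0.2 equiv), MeOH, 0 °C, Ar
Reagents that add atoms: mCPBA (3-chloroperoxybenzoic acid), O=C(OO)c1cccc(Cl)c1
Why: In this Baeyer–Villiger (Dakin-type) oxidation the trioxygenated aryl group migrates in the Criegee adduct far faster than hydrogen and faster than the peracid attacks the other rings, and mild methanolysis of 16 frees the phenol.

Step 11
Reactants: 17 2,4-dimethoxy-6-[2,4,6-trimethoxy-3,5-bis(2,4,6-trimethoxyphenyl)phenoxy]phenol; 12 1-bromo-3,5-dimethoxybenzene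
Product: 18 2-(3,5-dimethoxyphenoxy)-1,5-dimethoxy-3-[2,4,6-trimethoxy-3,5-bis(2,4,6-trimethoxyphenyl)phenoxy]benzene (tridecamethyl ether of the target)
Conditions: 12 (3 equiv), CuI (30 mol %), picolinic acid (60 mol %), K3PO4 (3 equiv), dry degassed DMSO, 110 °C, Ar
Reagents that add atoms: none
Why: This second Ullmann diaryl ether synthesis pairs the hindered phenol with an aryl bromide that has no ortho substituent and is used in excess, which is the favourable combination for this catalyst.

Step 12
Reactants: 18 tridecamethyl ether of the target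
Product: 19 4-(3,5-dihydroxyphenoxy)-5-[2,4,6-trihydroxy-3,5-bis(2,4,6-trihydroxyphenyl)phenoxy]benzene-1,3-diol (CNP0228669.0)
Conditions: BBr3 (40 equiv, 1 M in CH2Cl2), CH2Cl2, −78 °C to rt, then 40 °C, 24–48 h; ice-water, EtOAc extraction; Sephadex LH-20 (MeOH), Ar
Reagents that add atoms: none
Why: In this Lewis-acid ether cleavage BBr3 binds each methoxy oxygen and bromide removes the methyl group by SN2, the diaryl ether and biaryl bonds offer no sp3 carbon and survive, and an aqueous rather than methanolic quench avoids acid-catalysed re-etherification of the phloroglucinol rings.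

## Compound list
1 | 2,6-dichloro-1,4-benzoquinone | O=C1C=C(Cl)C(=O)C(Cl)=C1 | starting material
2 | 1,3,5-trimethoxybenzene | COc1cc(OC)cc(OC)c1 | starting material
3 | monoaryl hydroquinone: 2,6-dichloro-3-(2,4,6-trimethoxyphenyl)benzene-1,4-diol | COc1cc(OC)c(c(OC)c1)-c1c(O)cc(Cl)c(O)c1Cl | intermediate
4 | 2,6-dichloro-3-(2,4,6-trimethoxyphenyl)-1,4-benzoquinone | O=C1C=C(Cl)C(=O)C(Cl)=C1c1c(OC)cc(OC)cc1OC | intermediate
5 | diaryl hydroquinone: 2,6-dichloro-3,5-bis(2,4,6-trimethoxyphenyl)benzene-1,4-diol | COc1cc(OC)c(c(OC)c1)-c1c(O)c(-c2c(OC)cc(OC)cc2OC)c(Cl)c(O)c1Cl | intermediate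
6 | 2,6-dichloro-3,5-bis(2,4,6-trimethoxyphenyl)-1,4-benzoquinone | O=C1C(c2c(OC)cc(OC)cc2OC)=C(Cl)C(=O)C(Cl)=C1c1c(OC)cc(OC)cc1OC | intermediate
7 | 2,6-dimethoxy-3,5-bis(2,4,6-trimethoxyphenyl)-1,4-benzoquinone | O=C1C(c2c(OC)cc(OC)cc2OC)=C(OC)C(=O)C(OC)=C1c1c(OC)cc(OC)cc1OC | intermediate
8 | 2,6-dimethoxy-3,5-bis(2,4,6-trimethoxyphenyl)benzene-1,4-diol | COc1cc(OC)c(c(OC)c1)-c1c(O)c(-c2c(OC)cc(OC)cc2OC)c(OC)c(O)c1OC | intermediate
9 | 4-hydroxy-2,6-dimethoxy-3,5-bis(2,4,6-trimethoxyphenyl)phenyl pivalate | COc1cc(OC)c(c(OC)c1)-c1c(O)c(-c2c(OC)cc(OC)cc2OC)c(OC)c(OC(=O)C(C)(C)C)c1OC | intermediate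
10 | 2,4,6-trimethoxy-3,5-bis(2,4,6-trimethoxyphenyl)phenyl pivalate | COc1cc(OC)c(c(OC)c1)-c1c(OC)c(-c2c(OC)cc(OC)cc2OC)c(OC)c(OC(=O)C(C)(C)C)c1OC | intermediate
11 | 2,4,6-trimethoxy-3,5-bis(2,4,6-trimethoxyphenyl)phenol | COc1cc(OC)c(c(OC)c1)-c1c(OC)c(-c2c(OC)cc(OC)cc2OC)c(OC)c(O)c1OC | intermediate
12 | 1-bromo-3,5-dimethoxybenzene | COc1cc(Br)cc(OC)c1 | starting material
13 | aryl iminium salt: [(2-bromo-4,6-dimethoxyphenyl)methylidene]dimethylammonium dichlorophosphate | C[N+](C)=Cc1c(Br)cc(OC)cc1OC.[O-]P(=O)(Cl)Cl | intermediate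
14 | 2-bromo-4,6-dimethoxybenzaldehyde | O=Cc1c(Br)cc(OC)cc1OC | intermediate
15 | 2,4-dimethoxy-6-[2,4,6-trimethoxy-3,5-bis(2,4,6-trimethoxyphenyl)phenoxy]benzaldehyde | COc1cc(OC)c(C=O)c(c1)Oc1c(OC)c(-c2c(OC)cc(OC)cc2OC)c(OC)c(-c2c(OC)cc(OC)cc2OC)c1OC | intermediate
16 | aryl formate: 2,4-dimethoxy-6-[2,4,6-trimethoxy-3,5-bis(2,4,6-trimethoxyphenyl)phenoxy]phenyl formate | COc1cc(OC)c(OC=O)c(c1)Oc1c(OC)c(-c2c(OC)cc(OC)cc2OC)c(OC)c(-c2c(OC)cc(OC)cc2OC)c1OC | intermediate
17 | 2,4-dimethoxy-6-[2,4,6-trimethoxy-3,5-bis(2,4,6-trimethoxyphenyl)phenoxy]phenol | COc1cc(OC)c(O)c(c1)Oc1c(OC)c(-c2c(OC)cc(OC)cc2OC)c(OC)c(-c2c(OC)cc(OC)cc2OC)c1OC | intermediate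
18 | 2-(3,5-dimethoxyphenoxy)-1,5-dimethoxy-3-[2,4,6-trimethoxy-3,5-bis(2,4,6-trimethoxyphenyl)phenoxy]benzene | COc1cc(OC)cc(Oc2c(OC)cc(OC)cc2Oc2c(OC)c(-c3c(OC)cc(OC)cc3OC)c(OC)c(-c3c(OC)cc(OC)cc3OC)c2OC)c1 | intermediate
19 | 4-(3,5-dihydroxyphenoxy)-5-[2,4,6-trihydroxy-3,5-bis(2,4,6-trihydroxyphenyl)phenoxy]benzene-1,3-diol (CNP0228669.0, achiral) | Oc1cc(O)cc(Oc2c(O)cc(O)cc2Oc2c(O)c(-c3c(O)cc(O)cc3O)c(O)c(-c3c(O)cc(O)cc3O)c2O)c1 | target

## Step count and risks
Total step count: 12.
Longest linear sequence: 11 steps (steps 1–7 and 9–12, from 1). Step 8 is a one-step side branch.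

**Risk 1, step 9.** The phenol carries two ortho methoxy groups buttressed by rings D and E, the bromide has an ortho substituent, and the electron-rich phenoxide can be oxidised by copper and traces of air.
- The fallback sets out from 11 and comes back at 15. It gives up copper catalysis for an uncatalysed nucleophilic aromatic substitution on a fluoride.
- Bought 1-fluoro-3,5-dimethoxybenzene is formylated with POCl3/DMF by way of the fluoroaryl iminium dichlorophosphate F1. Its hydrolysis gives 2-fluoro-4,6-dimethoxybenzaldehyde F2.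
- Compounds 11 and F2 are then heated with Cs2CO3 in DMSO at 120 °C. The oxygen of 11 adds ortho to the formyl group and fluoride leaves, giving 15.

**Risk 2, step 11.** This is a late coupling of a precious phenol whose hydroxyl lies between a methoxy group and the very large ring C aryloxy group.
- The fallback sets out from 17 (with 2 as auxiliary arene) and comes back at 18. It replaces catalysis by metal-free ligand coupling at trivalent iodine.
- Bought 1-iodo-3,5-dimethoxybenzene is oxidised with mCPBA and TsOH·H2O in MeCN to 1-[hydroxy(tosyloxy)iodo]-3,5-dimethoxybenzene F3.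
- F3 is condensed in the same flask with 2 to give (3,5-dimethoxyphenyl)(2,4,6-trimethoxyphenyl)iodonium tosylate F4.
- Compound 17, KOtBu and F4 in toluene at rt to 50 °C give 18. The trimethoxyphenyl group stays on iodine as the non-transferring ligand, and this type of arylation is little affected by ortho substituents on the phenol.

**Risk 3, step 12.** Thirteen cleavages must all go to completion. The product is polar and air-sensitive, and its 2,2'-dihydroxybiaryl units can close to dibenzofurans in hot acid.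
- The fallback sets out from 18 and comes back at 19. It changes from direct isolation to a capture-and-release sequence.
- The crude material from the BBr3 cleavage is not purified. It is peracetylated (Ac2O, pyridine, DMAP cat., rt) to the tridecaacetate of the target F5.
- F5 is stable to air and silica gel, so incompletely cleaved material can be separated and returned to BBr3.
- Pure F5 is then deacetylated under near-neutral, reducing conditions (N2H4·H2O, MeCN, 0 °C, Ar) to give 19.

## Further compounds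
F1 | step 9 | [(2-fluoro-4,6-dimethoxyphenyl)methylidene]dimethylammonium dichlorophosphate | C[N+](C)=Cc1c(F)cc(OC)cc1OC.[O-]P(=O)(Cl)Cl
F2 | step 9 | 2-fluoro-4,6-dimethoxybenzaldehyde | O=Cc1c(F)cc(OC)cc1OC
F3 | step 11 | 1-[hydroxy(tosyloxy)iodo]-3,5-dimethoxybenzene | COc1cc(OC)cc(c1)I(O)OS(=O)(=O)c1ccc(C)cc1
F4 | step 11 | (3,5-dimethoxyphenyl)(2,4,6-trimethoxyphenyl)iodonium tosylate | COc1cc(OC)cc(c1)[I+]c1c(OC)cc(OC)cc1OC.Cc1ccc(cc1)S(=O)(=O)[O-]
F5 | step 12 | tridecaacetate of the target | CC(=O)Oc1cc(OC(C)=O)cc(Oc2c(OC(C)=O)cc(OC(C)=O)cc2Oc2c(OC(C)=O)c(-c3c(OC(C)=O)cc(OC(C)=O)cc3OC(C)=O)c(OC(C)=O)c(-c3c(OC(C)=O)cc(OC(C)=O)cc3OC(C)=O)c2OC(C)=O)c1
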